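**Strategy.** The route rests on disconnecting ring A at C1–C10. The target's cis ring fusion (C5–H and the C20 methyl on quaternary C10 on one face), with oxygen at C3 beside fully substituted C4, is the signature of an anionic oxy-Cope shift. The potassium alkoxide of a 2-vinylbicyclo[2.2.2]oct-5-en-2-ol forms C1–C10, breaks C3–C8 and thereby closes ring A, sets C10 relative to C5 and delivers the C3 carbonyl in one operation. The precursor is a dearomatisation-derived, enantiopure bicyclooctenol in which C4 already carries both hydroxymethyl carbons as a spiro acetonide and the C9=C10 bridge bears the angular methyl and the C11–C12 chain.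

Key step: step 12

Remarks.
- Labdane numbering is used for every intermediate: ring A is C1–C5 and C10, ring B is C5–C10, the chain is C11–C12, the butenolide is C13–C16, C17 sits on C8, C18 and C19 on C4, C20 on C10.
- The target SMILES encodes (3R,5R,9R,10S): H5, C20, the C3 hydroxyl and the C11 chain lie on one face, so the decalin is cis-fused, and the route is built for this fusion.
- Assumption: in the thermal cycloaddition of step 5 the diene is taken to add to the Cα-Si face of the (2S)-N-acryloylsultam (anti to the pseudo-axial sulfonyl oxygen in the s-cis conformer with C=O anti to SO2). The two endo adducts are separable diastereomers, so the route does not depend on the level of induction, and the (2R)-sultam would be used if the sense proved opposite.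

Step 1
Reactants: 1 2-methoxy-4-methylphenol
Product: 2 2-methoxy-4-methylphenyl acetate
Conditions: Ac2O, pyridine, DMAP (cat.), CH2Cl2, 0 °C → rt
Reagents that add atoms: acetic anhydride (CC(=O)OC(C)=O)
Why: O-acylation of the phenol (nucleophilic acyl substitution) weakens its directing power so that the methoxy group controls the next substitution.

Step 2
Reactants: 2 2-methoxy-4-methylphenyl acetate
Product: 3 5-bromo-2-methoxy-4-methylphenyl acetate
Conditions: NBS, MeCN, 0 °C → rt
Reagents that add atoms: N-bromosuccinimide (O=C1CCC(=O)N1Br)
Why: Electrophilic aromatic bromination should occur para to the methoxy group (ring C5, ortho to methyl), since acetoxy is the weaker director and the position between methoxy and methyl is crowded.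

Step 3
Reactants: 3 5-bromo-2-methoxy-4-methylphenyl acetate; 4 potassium (2-benzyloxyethyl)trifluoroborate
Product: 6 5-(2-benzyloxyethyl)-2-methoxy-4-methylphenol, via aryl acetate 5 (not isolated)
Conditions: Pd(OAc)2 (cat.), RuPhos, K2CO3, toluene/H2O, 80 °C; then MeOH, rt
Reagents that add atoms: none
Why: Suzuki–Miyaura coupling of the primary alkyltrifluoroborate with the aryl bromide installs the future C11–C12 chain, and carbonate-catalysed methanolysis of the aryl acetate in the same flask frees the phenol needed for dearomatisation.

Step 4
Reactants: 7 (2S)-bornane-10,2-sultam; 8 acryloyl chloride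
Product: 10 N-acryloyl-(2S)-bornane-10,2-sultam, via sodium sultamide 9 (not isolated)
Conditions: NaH, toluene, 0 °C → rt; then 8, rt
Reagents that add atoms: none
Why: N-acylation of the sodium sulfonamide by the acid chloride gives the chiral acrylamide that serves as a resolvable ethylene equivalent.

Step 5
Reactants: 6 5-(2-benzyloxyethyl)-2-methoxy-4-methylphenol; 10 N-acryloyl-(2S)-bornane-10,2-sultam
Product: 12 endo Diels–Alder adduct (sultam imide of the 3-oxo-4,4-dimethoxy bicycle), via masked o-benzoquinone 11 (not isolated)
Conditions: PhI(OAc)2, MeOH/CH2Cl2, 0 °C → rt, 6 added slowly to oxidant and 10 (excess, recovered); endo diastereomers separated by crystallisation or chromatography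
Reagents that add atoms: methanol (CO)
Why: Oxidative dearomatisation of the 2-methoxyphenol in methanol gives the 6,6-dimethoxycyclohexa-2,4-dienone, which is trapped in an endo Diels–Alder reaction (acyl-bearing carbon bonding to C8, the terminus next to the carbonyl); attack on the acryloyl Cα-Si face sets C5, C7 (R) and C8, and the adduct from the other face is a removable diastereomer.

Step 6
Reactants: 12 endo Diels–Alder adduct
Product: 13 bicyclic keto acid (7-carboxylic acid, carboxyl syn to C9=C10)
Conditions: LiOH, THF/H2O, 0 °C → rt; aq. HCl to pH 3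
Reagents that add atoms: lithium hydroxide ([Li+].[OH-])
Why: Hydroxide attacks the exocyclic acyl carbon of the N-acylsultam (acyl substitution), releasing the acid and the recoverable auxiliary; C7 is removed in the next step, so its epimerisation would not matter.

Step 7
Reactants: 13 bicyclic keto acid
Product: 15 4,4-dimethoxy bicyclic ketone (C6 and C7 both CH2), via thiohydroxamate ester 14 (not isolated)
Conditions: N-hydroxypyridine-2-thione, DCC, DMAP (cat.), CH2Cl2, dark, 0 °C → rt; then t-BuSH (large excess), visible light, 0 °C
Reagents that add atoms: none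
Why: Barton reductive decarboxylation: the thiohydroxamate ester fragments to the C7 radical, which the excess thiol should quench by hydrogen transfer faster than it can add across to the C9=C10 bridge, reducing the acrylate unit to an ethano bridge.

Step 8
Reactants: 15 4,4-dimethoxy bicyclic ketone
Product: 17 bicyclic ketone with C4H2, via monomethoxy ketone 16 (not isolated)
Conditions: SmI2, THF/MeOH, −78 °C → rt
Reagents that add atoms: none
Why: SmI2 cleaves both C–O bonds α to the ketone by successive electron transfer through samarium enolates that methanol protonates (known reductive removal of α-alkoxy groups from ketones), leaving C4 as the only enolisable position.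

Step 9
Reactants: 17 bicyclic ketone with C4H2
Product: 19 4,4-bis(hydroxymethyl) bicyclic ketone, via mono(hydroxymethyl) ketone 18 (not isolated)
Conditions: aq. CH2O (excess), K2CO3 (cat.), THF/MeOH, rt
Reagents that add atoms: formaldehyde (C=O)
Why: Twofold crossed aldol addition of formaldehyde can occur only at C4 because the other α-carbon, C8, is a bridgehead that cannot enolise; this installs C18 and C19, and C4 is not stereogenic.

Step 10
Reactants: 19 4,4-bis(hydroxymethyl) bicyclic ketone
Product: 20 spiro acetonide ketone
Conditions: Me2C(OMe)2, PPTS (cat.), acetone, rt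
Reagents that add atoms: 2,2-dimethoxypropane (COC(C)(C)OC)
Why: Acid-catalysed transketalisation ties the 1,3-diol into a 2,2-dimethyl-1,3-dioxane, which blocks retro-aldol loss of formaldehyde in the basic steps that follow.

Step 11
Reactants: 20 spiro acetonide ketone; 21 vinylmagnesium bromide
Product: 22 vinyl carbinol (vinyl on C3 on the side of the C9=C10 bridge)
Conditions: THF, −78 °C → 0 °C; sat. aq. NH4Cl
Reagents that add atoms: none
Why: Grignard 1,2-addition to the non-enolisable ketone should occur from the face flanked by the C9=C10 etheno bridge, which is less hindered than the face under the C6–C7 hydrogens, placing the vinyl group syn to the alkene and setting C3 of the carbinol.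

Step 12
Reactants: 22 vinyl carbinol
Product: 25 cis-fused decalin 3-ketone (C8=C9, C4 spiro acetonide, 12-benzyloxy), via potassium alkoxide 23 (not isolated), via potassium enolate 24 (not isolated)
Conditions: KH, 18-crown-6, THF, 0 °C → rt (reflux if needed); sat. aq. NH4Cl, −78 °C
Reagents that add atoms: none
Why: Deprotonation gives the potassium alkoxide, whose 1,5-diene C1=C2–C3–C8–C9=C10 undergoes an anion-accelerated [3,3] sigmatropic shift through the only accessible boat-like array, forming C1–C10 and breaking C3–C8. The closest known reaction type is the anionic oxy-Cope rearrangement of vinyl carbinols derived from bicyclo[2.2.2]octenones to cis-decalins. Ring A (C1–C5, C10) closes by this pericyclic bond formation, suprafacial on both allyl halves, while the bicycle opens into six-membered ring B. The new quaternary stereocentre C10 is controlled by the bicyclic frame: C1 can reach C10 only from the face of the etheno bridge that is turned toward the carbinol bridge, so C1–C10 and C4–C5 end up cis on ring B and H5 and C20 are cis. The step needs [3,3] reorganisation to win over heterolytic C3–C8 fragmentation; this is secured by the syn vinyl/alkene geometry fixed in step 11, by the crown ether that frees the alkoxide charge, and by the delocalised C2=C3 enolate that forms. Protonation on quench gives the C3 ketone and leaves the C8=C9 alkene for ring B elaboration.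

Step 13
Reactants: 25 cis-fused decalin 3-ketone
Product: 26 3,12-diol (3-OH cis to C20)
Conditions: Li, liquid NH3/THF, −78 → −33 °C; NH4Cl
Reagents that add atoms: none
Why: Birch-type dissolving-metal reduction converts the C3 ketone through its ketyl into the thermodynamically preferred equatorial alcohol, which lies cis to C20 and H5 in the ring A chair that keeps quaternary C4 equatorial on ring B, and the same reagent cleaves the benzyl ether by reductive C–O scission while the isolated alkene is inert.

Step 14
Reactants: 26 3,12-diol
Product: 27 12-iodide (free 3-OH)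
Conditions: I2, PPh3, imidazole, CH2Cl2, 0 °C → rt
Reagents that add atoms: iodine (II)
Why: Appel-type iodination is selective for the primary alcohol, because the secondary C3 hydroxyl is neopentyl-like next to quaternary C4.

Step 15
Reactants: 27 12-iodide
Product: 28 3-O-triethylsilyl 12-iodide
Conditions: TESOTf, 2,6-lutidine, CH2Cl2, −78 °C
Reagents that add atoms: triethylsilyl trifluoromethanesulfonate (CC[Si](CC)(CC)OS(=O)(=O)C(F)(F)F)
Why: Silylation with the silyl triflate and a non-nucleophilic base (which does not displace the iodide) masks the only protic group before the organozinc and Lewis-acid steps, and the silyl ether is shed with the acetonide at the end.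

Step 16
Reactants: 28 3-O-triethylsilyl 12-iodide; 29 3-bromofuran-2(5H)-one
Product: 31 butenolide (C12–C13 joined, C8=C9 still in place), via alkylzinc iodide 30 (not isolated)
Conditions: Zn dust (activated), LiCl, THF, rt → 40 °C; then 29, Pd(OAc)2 (cat.), SPhos, THF, rt → 50 °C
Reagents that add atoms: none
Why: Negishi cross-coupling: zinc inserts into the primary C–I bond and the alkylzinc iodide, which tolerates the silyl ether, the acetonide and the lactone, couples with the alkenyl bromide under zerovalent palladium catalysis to form C12–C13.

Step 17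
Reactants: 31 butenolide
Product: 32 8,9-epoxide (oxygen on the face of H5 and C20)
Conditions: mCPBA, NaHCO3, CH2Cl2, 0 °C
Reagents that add atoms: 3-chloroperoxybenzoic acid (OOC(=O)c1cccc(Cl)c1)
Why: Prilezhaev epoxidation of the electron-rich trisubstituted C8=C9 alkene (the butenolide alkene is electron-poor) is expected on the convex face of the cis-decalin, because the other face is screened by the pseudo-axial C1 of ring A; this sets C8 and C9 of the epoxide.

Step 18
Reactants: 32 8,9-epoxide
Product: 33 8-ketone (H9 trans to C20, C11 chain cis to C20)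
Conditions: BF3·OEt2, CH2Cl2, −78 °C, short contact; sat. aq. NaHCO3
Reagents that add atoms: none
Why: Meinwald rearrangement: the Lewis acid opens the epoxide at tertiary C9 and the C8 hydrogen migrates to C9 on the face opposite the departing oxygen (stereospecific 1,2-hydride shift), so the C8 ketone forms with the C11 chain on the face of C20, which sets C9.

Step 19
Reactants: 33 8-ketone
Product: 34 8(17)-methylene compound (protected target)
Conditions: Zn, CH2Br2, TiCl4, THF/CH2Cl2, 0 °C → rt
Reagents that add atoms: dibromomethane (BrCBr)
Why: Takai–Lombardo methylenation with the zinc/titanium methylene reagent is non-basic, so the epimerisable C9 centre next to the ketone is preserved, and the reagent does not olefinate the lactone carbonyl.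

Step 20
Reactants: 34 8(17)-methylene compound
Product: 35 CNP0146463.1 (target)
Conditions: p-TsOH·H2O (cat.), MeOH, 0 °C → rt
Reagents that add atoms: none
Why: Mild acid-catalysed methanolysis removes the isopropylidene acetal and the triethylsilyl ether together, releasing the C3, C18 and C19 hydroxyls under conditions that should not isomerise the exocyclic C8=C17 alkene.

**Compound list**

1 | 2-methoxy-4-methylphenol | Cc1ccc(O)c(OC)c1 | starting material
2 | 2-methoxy-4-methylphenyl acetate | CC(=O)Oc1ccc(C)cc1OC | intermediate
3 | 5-bromo-2-methoxy-4-methylphenyl acetate | CC(=O)Oc1cc(Br)c(C)cc1OC | intermediate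
4 | potassium (2-benzyloxyethyl)trifluoroborate | [K+].F[B-](F)(F)CCOCc1ccccc1 | starting material
5 | 5-(2-benzyloxyethyl)-2-methoxy-4-methylphenyl acetate | CC(=O)Oc1cc(CCOCc2ccccc2)c(C)cc1OC | intermediate (not isolated)
6 | 5-(2-benzyloxyethyl)-2-methoxy-4-methylphenol | Oc1cc(CCOCc2ccccc2)c(C)cc1OC | intermediate
7 | (2S)-bornane-10,2-sultam (camphorsultam, nitrogen exo on C2) | N1[C@H]2C[C@@H]3CC[C@@]2(CS1(=O)=O)C3(C)C | starting material
8 | acryloyl chloride | C=CC(=O)Cl | starting material
9 | sodium salt of 7 | [Na+].[N-]1[C@H]2C[C@@H]3CC[C@@]2(CS1(=O)=O)C3(C)C | intermediate (not isolated)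
10 | N-acryloyl-(2S)-bornane-10,2-sultam | C=CC(=O)N1[C@H]2C[C@@H]3CC[C@@]2(CS1(=O)=O)C3(C)C | intermediate
11 | 3-(2-benzyloxyethyl)-6,6-dimethoxy-4-methylcyclohexa-2,4-dien-1-one (masked o-benzoquinone) | O=C1C=C(CCOCc2ccccc2)C(C)=CC1(OC)OC | intermediate (not isolated)
12 | endo adduct: bicyclo[2.2.2]octene with C3 ketone, C4(OMe)2, bridgeheads C5 and C8, bridge C9(CH2CH2OBn)=C10(CH3), bridge C6H2–C7H(CO–sultam); acyl group on C7 (R) syn to C9=C10 | O=C1C(OC)(OC)[C@@H]2C[C@@H](C(=O)N3[C@H]4C[C@@H]5CC[C@@]4(CS3(=O)=O)C5(C)C)[C@H]1C(CCOCc1ccccc1)=C2C | intermediate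
13 | 7-carboxylic acid of the same bicycle (7R, carboxyl syn to C9=C10) | O=C1C(OC)(OC)[C@@H]2C[C@@H](C(=O)O)[C@H]1C(CCOCc1ccccc1)=C2C | intermediate
14 | 2-thioxopyridin-1(2H)-yl ester of 13 | O=C1C(OC)(OC)[C@@H]2C[C@@H](C(=O)ON3C=CC=CC3=S)[C@H]1C(CCOCc1ccccc1)=C2C | intermediate (not isolated)
15 | 4,4-dimethoxy bicyclic ketone (C3=O; C6, C7 = CH2; C9 chain, C10 methyl) | O=C1C(OC)(OC)[C@@H]2CC[C@H]1C(CCOCc1ccccc1)=C2C | intermediate
16 | 4-methoxy bicyclic ketone (C4 epimers) | O=C1C(OC)[C@@H]2CC[C@H]1C(CCOCc1ccccc1)=C2C | intermediate (not isolated)
17 | bicyclic ketone with C4H2 | O=C1C[C@@H]2CC[C@H]1C(CCOCc1ccccc1)=C2C | intermediate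
18 | 4-(hydroxymethyl) bicyclic ketone (C4 epimers) | O=C1C(CO)[C@@H]2CC[C@H]1C(CCOCc1ccccc1)=C2C | intermediate (not isolated)
19 | 4,4-bis(hydroxymethyl) bicyclic ketone | O=C1C(CO)(CO)[C@@H]2CC[C@H]1C(CCOCc1ccccc1)=C2C | intermediate
20 | spiro acetonide ketone (C4 is C5 of a 2,2-dimethyl-1,3-dioxane) | O=C1C2(COC(C)(C)OC2)[C@@H]3CC[C@H]1C(CCOCc1ccccc1)=C3C | intermediate
21 | vinylmagnesium bromide | C=C[Mg]Br | starting material
22 | vinyl carbinol: C3 bears OH and vinyl, vinyl syn to the C9=C10 bridge, hydroxyl toward C6–C7 | C=C[C@@]1(O)C2(COC(C)(C)OC2)[C@@H]3CC[C@H]1C(CCOCc1ccccc1)=C3C | intermediate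
23 | potassium alkoxide of 22 | C=C[C@@]1([O-])C2(COC(C)(C)OC2)[C@@H]3CC[C@H]1C(CCOCc1ccccc1)=C3C.[K+] | intermediate (not isolated)
24 | potassium C2=C3 enolate of 25 | C1CC[C@H]2C3(COC(C)(C)OC3)C([O-])=CC[C@@]2(C)C=1CCOCc1ccccc1.[K+] | intermediate (not isolated)
25 | cis-fused decalin: C3 ketone, C4 spiro acetonide (O18, O19), H5 and C20 cis, C8=C9, C9–CH2CH2OBn | C1CC[C@H]2C3(COC(C)(C)OC3)C(=O)CC[C@@]2(C)C=1CCOCc1ccccc1 | intermediate
26 | 3,12-diol of the same decalin (3-OH cis to C20) | C1CC[C@H]2C3(COC(C)(C)OC3)[C@H](O)CC[C@@]2(C)C=1CCO | intermediate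
27 | 12-iodo 3-alcohol | C1CC[C@H]2C3(COC(C)(C)OC3)[C@H](O)CC[C@@]2(C)C=1CCI | intermediate
28 | 12-iodo 3-O-triethylsilyl ether | C1CC[C@H]2C3(COC(C)(C)OC3)[C@H](O[Si](CC)(CC)CC)CC[C@@]2(C)C=1CCI | intermediate
29 | 3-bromofuran-2(5H)-one | O=C1OCC=C1Br | starting material
30 | C12 alkylzinc iodide from 28 | C1CC[C@H]2C3(COC(C)(C)OC3)[C@H](O[Si](CC)(CC)CC)CC[C@@]2(C)C=1CC[Zn]I | intermediate (not isolated)
31 | butenolide: C12 bonded to C13 of the 2(5H)-furanone, C8=C9, 3-OTES, acetonide | C1CC[C@H]2C3(COC(C)(C)OC3)[C@H](O[Si](CC)(CC)CC)CC[C@@]2(C)C=1CCC1=CCOC1=O | intermediate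
32 | 8,9-epoxide of 31, oxygen on the face of H5 and C20 | [C@@H]14CC[C@H]2C3(COC(C)(C)OC3)[C@H](O[Si](CC)(CC)CC)CC[C@@]2(C)[C@@]1(O4)CCC1=CCOC1=O | intermediate
33 | 8-ketone, H9 trans to C20 and C11 cis to C20 | O=C1CC[C@H]2C3(COC(C)(C)OC3)[C@H](O[Si](CC)(CC)CC)CC[C@@]2(C)[C@@H]1CCC1=CCOC1=O | intermediate
34 | 8(17)-methylene compound, 3-OTES, 18,19-acetonide | C=C1CC[C@H]2C3(COC(C)(C)OC3)[C@H](O[Si](CC)(CC)CC)CC[C@@]2(C)[C@@H]1CCC1=CCOC1=O | intermediate
35 | CNP0146463.1: cis-fused (3R,5R,9R,10S)-3,18,19-trihydroxylabda-8(17),13-dien-16,15-olide | C=C1CC[C@H]2C(CO)(CO)[C@H](O)CC[C@@]2(C)[C@@H]1CCC1=CCOC1=O | target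

**Step count.** Total: 20 steps. Longest linear sequence: 19 steps (steps 1–3, then 5–20); step 4 is a one-step side branch.

**Steps most likely to fail**

Step 12 (key step). The alkoxide may not rearrange, because the C9=C10 bridge is tetrasubstituted and a quaternary centre has to form, or it may cleave heterolytically at C3–C8 and give non-Cope products. The fallback sets out from 22. Silylation (TMSCl, imidazole, CH2Cl2) gives the trimethylsilyl ether F1, which is heated in o-dichlorobenzene at 200–220 °C in a sealed, base-washed vessel. The neutral thermal siloxy-Cope shift through the same boat array should give the trimethylsilyl enol ether F2, and K2CO3 in methanol converts F2 into 25, where the route resumes.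

Step 18. After ionisation at C9, proton loss from C11 (allylic alcohol), migration of C7 (ring contraction) or a shift of C1 or C20 from C10 may compete with the C8 hydride shift, and the Lewis acid may strip the acetonide or silyl ether.

Step 5. The masked o-benzoquinone may dimerise faster than the bulky acrylamide traps it, and facial discrimination by the auxiliary in a thermal cycloaddition may be poor, so that much material is lost to the unwanted diastereomer. The fallback sets out from phenol 6. The same oxidation in methanol with a large excess of methyl acrylate should give the racemic endo methyl ester F3. Preparative chromatography on a chiral stationary phase gives the single enantiomer F4, and LiOH in aqueous THF saponifies F4 to acid 13, where the route resumes.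

**Further compounds**

F1 | step 12 | trimethylsilyl ether of vinyl carbinol 22 | C=C[C@@]1(O[Si](C)(C)C)C2(COC(C)(C)OC2)[C@@H]3CC[C@H]1C(CCOCc1ccccc1)=C3C
F2 | step 12 | trimethylsilyl C2=C3 enol ether of 25 | C1CC[C@H]2C3(COC(C)(C)OC3)C(O[Si](C)(C)C)=CC[C@@]2(C)C=1CCOCc1ccccc1
F3 | step 5 | racemic endo methyl ester of acid 13 (relative configuration drawn) | O=C1C(OC)(OC)[C@@H]2C[C@@H](C(=O)OC)[C@H]1C(CCOCc1ccccc1)=C2C
F4 | step 5 | methyl ester of acid 13, single enantiomer (7R) | O=C1C(OC)(OC)[C@@H]2C[C@@H](C(=O)OC)[C@H]1C(CCOCc1ccccc1)=C2C
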